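**Plan**

- Retrosynthetic cuts, in order: the C–OOH bond of the side-chain hydroperoxide (ene reaction of a prenyl ketone), the C6–O acyl bond, the side-chain C(=O)–CH2 bond (prenyl addition to an enal), the C4–O and C5–O bonds (dihydroxylation), and last the two ring C–O bonds at C3 and C6 together (to O2 and a diene).
- Enabling feature: with the ring labelled C1 (side chain), C2 (CH2), C3 (CHOH), C4 (C(OH)CH3), C5 (C=O), C6 (CH–O-acyl), the C3 and C6 oxygens are 1,4-related across C4–C5, cis to each other and trans to the C1 substituent. They are the two ends of the O–O bridge of a 2,3-dioxabicyclo[2.2.2]oct-5-ene, whose C4=C5 alkene later carries the ketol.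
- Forward order: (R)-carvone → tosylhydrazone → Shapiro diene → singlet-oxygen [4+2] (the only ring-forming step; the dioxane ring is reopened by zinc) → bis-silyl cis-enediol → side-chain enal → ring dihydroxylation → prenyl addition → double oxidation → desilylation → C6 isovalerate → singlet-oxygen ene reaction.
- Stereochemistry: C1 comes from (R)-carvone; C3 and C6 from suprafacial O2 addition anti to the isopropenyl group; C4 from osmylation anti to the allylic silyloxy groups; C5 ends as the ketone; the E-alkene comes from the ene reaction.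

Key step: step 3

Remark: ring carbons keep the labels C1–C6 defined above in every intermediate; the side-chain carbinol of 16 forms as a mixture of epimers, which is of no consequence because step 9 oxidises it.

**Step 1**
Reactants: 1 (R)-carvone; 2 4-methylbenzenesulfonohydrazide
Product: 3 (R)-carvone (E)-tosylhydrazone
Conditions: TsNHNH2, MeOH, rt
Reagents that add atoms: 4-methylbenzenesulfonohydrazide (2), Cc1ccc(cc1)S(=O)(=O)NN
Why: Hydrazone condensation at the enone carbonyl leaves C1 untouched and should place the NHTs group on the side of the C6 methylene, where it later directs deprotonation.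

**Step 2**
Reactants: 3 (R)-carvone (E)-tosylhydrazone
Product: 5 (5R)-2-methyl-5-(prop-1-en-2-yl)cyclohexa-1,3-diene, via vinyllithium 4 (not isolated)
Conditions: MeLi (2.2 equiv), Et2O, 0 °C to rt; then H2O
Reagents that add atoms: none
Why: Shapiro reaction: the dianion formed by N–H and syn α′-CH2 deprotonation loses sulfinate and N2 to give the vinyllithium, whose protonation gives the homoannular diene, the known outcome for tosylhydrazones of α,β-unsaturated ketones; the stereocentre is not involved.

**Step 3**
Reactants: 5 (5R)-2-methyl-5-(prop-1-en-2-yl)cyclohexa-1,3-diene; 6 dioxygen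
Product: 7 (1R,4R,7S)-5-methyl-7-(prop-1-en-2-yl)-2,3-dioxabicyclo[2.2.2]oct-5-ene
Conditions: O2, tetraphenylporphyrin (cat.), hν (visible), CH2Cl2, −78 °C
Reagents that add atoms: dioxygen (6), O=O
Why: Sensitised singlet oxygen acts as a 2π partner in a concerted suprafacial [4+2] cycloaddition across the two termini of the locked s-cis ring diene, the reaction type by which cyclohexa-1,3-dienes are converted into ascaridole-type endoperoxides. The one ring closed is the six-membered 1,2-dioxene ring, which makes the [2.2.2] bicycle; it closes in a pericyclic event that forms both C–O bonds at once, not in a stepwise cyclisation. The two new stereocentres, the bridgeheads C3 and C6, are necessarily cis to each other because the addition is suprafacial. Their sense relative to C1 is set by the carvone-derived stereocentre, whose isopropenyl group sits on the sp3 carbon next to one diene terminus and shields its own face, so oxygen should add anti to it. The step needs this facial selectivity and needs cycloaddition to win over ene reactions; the cisoid diene reacts much faster with singlet oxygen than the 1,1-disubstituted isopropenyl alkene, and low temperature favours the cycloaddition. The syn adduct is the expected minor diastereomer and would be removed by chromatography here or after step 4.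

**Step 4**
Reactants: 7 (1R,4R,7S)-5-methyl-7-(prop-1-en-2-yl)-2,3-dioxabicyclo[2.2.2]oct-5-ene
Product: 8 (1R,4R,5S)-2-methyl-5-(prop-1-en-2-yl)cyclohex-2-ene-1,4-diol
Conditions: Zn, AcOH, CH2Cl2, 0 °C to rt
Reagents that add atoms: none
Why: Reductive O–O cleavage of a bicyclic endoperoxide with zinc in acetic acid is standard and gives the cis-2-ene-1,4-diol without touching either C–O bond, so C3 and C6 keep their configuration.

**Step 5**
Reactants: 8 (1R,4R,5S)-2-methyl-5-(prop-1-en-2-yl)cyclohex-2-ene-1,4-diol; 9 tert-butyldimethylsilyl chloride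
Product: 10 (1R,4R,5S)-1,4-bis(tert-butyldimethylsilyloxy)-2-methyl-5-(prop-1-en-2-yl)cyclohex-2-ene
Conditions: TBSCl, imidazole, DMF, rt to 40 °C
Reagents that add atoms: tert-butyldimethylsilyl chloride (9), CC(C)(C)[Si](C)(C)Cl
Why: Routine silylation of both secondary allylic hydroxyls masks C3–OH and C6–OH for the oxidations and the organometallic step, and the bulky pseudoaxial C3 silyloxy group later screens the lower face of the ring alkene.

**Step 6**
Reactants: 10 (1R,4R,5S)-1,4-bis(tert-butyldimethylsilyloxy)-2-methyl-5-(prop-1-en-2-yl)cyclohex-2-ene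
Product: 12 2-[(1S,2R,5R)-2,5-bis(tert-butyldimethylsilyloxy)-4-methylcyclohex-3-en-1-yl]prop-2-enal, via allylic alcohol 11 (not isolated)
Conditions: SeO2 (cat.), t-BuOOH, CH2Cl2, rt; then MnO2, rt
Reagents that add atoms: tert-butyl hydroperoxide, CC(C)(C)OO; selenium dioxide (catalytic oxygen carrier), O=[Se]=O
Why: Selenium dioxide allylic oxidation (ene reaction, then [2,3]-sigmatropic shift) should take place at the methyl group of the isopropenyl unit, as it does for isopropenyl groups on ring carbons next to an oxygenated carbon, while the ring alkene is deactivated and shielded by two allylic silyloxy groups; manganese dioxide then takes the primary allylic alcohol to the enal.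

**Step 7**
Reactants: 12 2-[(1S,2R,5R)-2,5-bis(tert-butyldimethylsilyloxy)-4-methylcyclohex-3-en-1-yl]prop-2-enal
Product: 13 2-[(1S,2S,3R,4R,5R)-2,5-bis(tert-butyldimethylsilyloxy)-3,4-dihydroxy-4-methylcyclohexyl]prop-2-enal
Conditions: OsO4 (cat.), NMO, acetone/H2O, rt
Reagents that add atoms: osmium tetroxide (catalytic), O=[Os](=O)(=O)=O; N-methylmorpholine N-oxide (terminal oxidant), C[N+]1([O-])CCOCC1
Why: Upjohn dihydroxylation: electrophilic OsO4 should prefer the trisubstituted ring alkene to the electron-poor enal alkene and add anti to both allylic silyloxy groups, the usual course for cyclic allylic ethers, which puts the C4 hydroxyl trans to the C3 oxygen and cis to the side chain (C5 is set too but is oxidised later).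

**Step 8**
Reactants: 13 2-[(1S,2S,3R,4R,5R)-2,5-bis(tert-butyldimethylsilyloxy)-3,4-dihydroxy-4-methylcyclohexyl]prop-2-enal; 14 prenyl chloride
Product: 16 bis-TBS prenyl carbinol triol (side chain CH2=C–CH(OH)–CH2–CH=C(CH3)2; carbinol epimers), via prenylbarium chloride 15 (not isolated)
Conditions: BaI2, lithium biphenylide, THF, rt; 14, −78 °C; then 13 (reagent in excess), −78 °C; H2O
Reagents that add atoms: prenyl chloride (14), CC(C)=CCCl
Why: Allylbarium reagents add to aldehydes in 1,2-fashion through their less substituted α-carbon at −78 °C, which should give the linear prenyl carbinol instead of the 1,1-dimethylallyl isomer; the excess reagent allows for the two free hydroxyls, and the new carbinol centre needs no control.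

**Step 9**
Reactants: 16 bis-TBS prenyl carbinol triol
Product: 17 (2S,3R,5S,6S)-3,6-bis(tert-butyldimethylsilyloxy)-2-hydroxy-2-methyl-5-(6-methyl-3-oxohepta-1,5-dien-2-yl)cyclohexan-1-one
Conditions: IBX, DMSO, rt
Reagents that add atoms: none
Why: IBX oxidises secondary alcohols without cleaving 1,2-diols, so the C5 carbinol should become the α-hydroxy ketone and the side-chain allylic carbinol the α-methylene ketone in one operation, the tertiary C4 hydroxyl staying free and the neutral medium keeping the prenyl alkene out of conjugation.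

**Step 10**
Reactants: 17 (2S,3R,5S,6S)-3,6-bis(tert-butyldimethylsilyloxy)-2-hydroxy-2-methyl-5-(6-methyl-3-oxohepta-1,5-dien-2-yl)cyclohexan-1-one
Product: 18 (2S,3R,5S,6S)-2,3,6-trihydroxy-2-methyl-5-(6-methyl-3-oxohepta-1,5-dien-2-yl)cyclohexan-1-one
Conditions: HF·pyridine, THF, 0 °C to rt
Reagents that add atoms: none
Why: Fluoride-driven desilylation under buffered, non-basic conditions should free both secondary hydroxyls without α-ketol rearrangement, retro-aldol cleavage or migration of the β,γ-alkene.

**Step 11**
Reactants: 18 (2S,3R,5S,6S)-2,3,6-trihydroxy-2-methyl-5-(6-methyl-3-oxohepta-1,5-dien-2-yl)cyclohexan-1-one; 19 isovaleryl chloride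
Product: 20 (1S,3S,4R,6S)-3,4-dihydroxy-3-methyl-6-(6-methyl-3-oxohepta-1,5-dien-2-yl)-2-oxocyclohexyl 3-methylbutanoate
Conditions: isovaleryl chloride (1.05 equiv), pyridine, CH2Cl2, −20 °C
Reagents that add atoms: 3-methylbutanoyl chloride (19), CC(C)CC(=O)Cl
Why: Site-selective acylation: in the preferred chair the C6 hydroxyl is an equatorial secondary α-ketol hydroxyl, whereas the C3 hydroxyl is axial and flanked by the fully substituted C4 and the C4 hydroxyl is tertiary, so one equivalent of acid chloride should esterify C6 only.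

**Step 12**
Reactants: 20 (1S,3S,4R,6S)-3,4-dihydroxy-3-methyl-6-(6-methyl-3-oxohepta-1,5-dien-2-yl)-2-oxocyclohexyl 3-methylbutanoate; 6 dioxygen
Product: 21 (1S,3S,4R,6S)-3,4-dihydroxy-6-[(4E)-6-hydroperoxy-6-methyl-3-oxohepta-1,4-dien-2-yl]-3-methyl-2-oxocyclohexyl 3-methylbutanoate
Conditions: O2, tetraphenylporphyrin (cat.), hν (visible), CH2Cl2, 0 °C
Reagents that add atoms: dioxygen (6), O=O
Why: Schenck ene reaction: singlet oxygen should bond to the dimethyl-substituted carbon of the prenyl alkene and take an allylic hydrogen from the methylene between alkene and ketone, moving the double bond into conjugation as the E-enone (the known behaviour of β,γ-unsaturated ketones), while the electron-poor α-methylene enone does not react; any secondary hydroperoxide from methyl abstraction would be removed by chromatography.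

**Compound list**

1 | (R)-carvone, (5R)-2-methyl-5-(prop-1-en-2-yl)cyclohex-2-en-1-one | C=C(C)[C@@H]1CC=C(C)C(=O)C1 | starting material
2 | 4-methylbenzenesulfonohydrazide | Cc1ccc(cc1)S(=O)(=O)NN | starting material
3 | (R)-carvone (E)-tosylhydrazone, N'-[(1E,5R)-2-methyl-5-(prop-1-en-2-yl)cyclohex-2-en-1-ylidene]-4-methylbenzenesulfonohydrazide | C=C(C)[C@@H]1CC=C(C)/C(=N/NS(=O)(=O)c2ccc(C)cc2)C1 | intermediate
4 | [(3R)-6-methyl-3-(prop-1-en-2-yl)cyclohexa-1,5-dien-1-yl]lithium (vinyllithium, not isolated) | C=C(C)[C@@H]1CC=C(C)C([Li])=C1 | intermediate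
5 | (5R)-2-methyl-5-(prop-1-en-2-yl)cyclohexa-1,3-diene | C=C(C)[C@@H]1CC=C(C)C=C1 | intermediate
6 | dioxygen (used as singlet oxygen) | O=O | starting material
7 | (1R,4R,7S)-5-methyl-7-(prop-1-en-2-yl)-2,3-dioxabicyclo[2.2.2]oct-5-ene (peroxide bridge anti to the isopropenyl group) | C=C(C)[C@@H]1C[C@@H](OO2)C(C)=C[C@H]12 | intermediate
8 | (1R,4R,5S)-2-methyl-5-(prop-1-en-2-yl)cyclohex-2-ene-1,4-diol (hydroxyls cis to each other, trans to isopropenyl) | C=C(C)[C@@H]1C[C@@H](O)C(C)=C[C@H]1O | intermediate
9 | tert-butyldimethylsilyl chloride | CC(C)(C)[Si](C)(C)Cl | starting material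
10 | (1R,4R,5S)-1,4-bis(tert-butyldimethylsilyloxy)-2-methyl-5-(prop-1-en-2-yl)cyclohex-2-ene | C=C(C)[C@@H]1C[C@@H](O[Si](C)(C)C(C)(C)C)C(C)=C[C@H]1O[Si](C)(C)C(C)(C)C | intermediate
11 | 2-[(1S,2R,5R)-2,5-bis(tert-butyldimethylsilyloxy)-4-methylcyclohex-3-en-1-yl]prop-2-en-1-ol (not isolated) | C=C(CO)[C@@H]1C[C@@H](O[Si](C)(C)C(C)(C)C)C(C)=C[C@H]1O[Si](C)(C)C(C)(C)C | intermediate
12 | 2-[(1S,2R,5R)-2,5-bis(tert-butyldimethylsilyloxy)-4-methylcyclohex-3-en-1-yl]prop-2-enal | C=C(C=O)[C@@H]1C[C@@H](O[Si](C)(C)C(C)(C)C)C(C)=C[C@H]1O[Si](C)(C)C(C)(C)C | intermediate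
13 | 2-[(1S,2S,3R,4R,5R)-2,5-bis(tert-butyldimethylsilyloxy)-3,4-dihydroxy-4-methylcyclohexyl]prop-2-enal (C4 and C5 hydroxyls cis to the side chain, trans to the silyloxy groups) | C=C(C=O)[C@@H]1C[C@@H](O[Si](C)(C)C(C)(C)C)[C@](C)(O)[C@H](O)[C@H]1O[Si](C)(C)C(C)(C)C | intermediate
14 | prenyl chloride, 1-chloro-3-methylbut-2-ene | CC(C)=CCCl | starting material
15 | (3-methylbut-2-en-1-yl)barium chloride (not isolated) | CC(C)=CC[Ba]Cl | intermediate
16 | (1R,2R,3S,4S,6R)-3,6-bis(tert-butyldimethylsilyloxy)-4-(3-hydroxy-6-methylhepta-1,5-dien-2-yl)-1-methylcyclohexane-1,2-diol (both epimers at the side-chain carbinol) | C=C(C(O)CC=C(C)C)[C@@H]1C[C@@H](O[Si](C)(C)C(C)(C)C)[C@](C)(O)[C@H](O)[C@H]1O[Si](C)(C)C(C)(C)C | intermediate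
17 | (2S,3R,5S,6S)-3,6-bis(tert-butyldimethylsilyloxy)-2-hydroxy-2-methyl-5-(6-methyl-3-oxohepta-1,5-dien-2-yl)cyclohexan-1-one | C=C(C(=O)CC=C(C)C)[C@@H]1C[C@@H](O[Si](C)(C)C(C)(C)C)[C@](C)(O)C(=O)[C@H]1O[Si](C)(C)C(C)(C)C | intermediate
18 | (2S,3R,5S,6S)-2,3,6-trihydroxy-2-methyl-5-(6-methyl-3-oxohepta-1,5-dien-2-yl)cyclohexan-1-one | C=C(C(=O)CC=C(C)C)[C@@H]1C[C@@H](O)[C@](C)(O)C(=O)[C@H]1O | intermediate
19 | isovaleryl chloride, 3-methylbutanoyl chloride | CC(C)CC(=O)Cl | starting material
20 | (1S,3S,4R,6S)-3,4-dihydroxy-3-methyl-6-(6-methyl-3-oxohepta-1,5-dien-2-yl)-2-oxocyclohexyl 3-methylbutanoate | C=C(C(=O)CC=C(C)C)[C@@H]1C[C@@H](O)[C@](C)(O)C(=O)[C@H]1OC(=O)CC(C)C | intermediate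
21 | (1S,3S,4R,6S)-3,4-dihydroxy-6-[(4E)-6-hydroperoxy-6-methyl-3-oxohepta-1,4-dien-2-yl]-3-methyl-2-oxocyclohexyl 3-methylbutanoate (CNP0239240.1) | C=C(C(=O)/C=C/C(C)(C)OO)[C@@H]1C[C@@H](O)[C@](C)(O)C(=O)[C@H]1OC(=O)CC(C)C | target

**Step count**

Total steps: 12. Longest linear sequence: 12 steps (1 → 21).

**Three steps most likely to fail**

Step 8, the prenyl addition. The organobarium reagent may attack through its γ-carbon, the C5 alkoxide may trigger migration of the neighbouring C6 silyl group, or the reagent may simply be consumed by the hydroxyls and by deprotonation of the enal. The fallback sets out from 13 and uses a neutral allylboration, in which regiochemistry is fixed by allylic transposition through a closed six-membered transition state and does not depend on the metal. The tertiary allylboronate 4,4,5,5-tetramethyl-2-(2-methylbut-3-en-2-yl)-1,3,2-dioxaborolane F5 would be made by copper-catalysed SN2′ borylation of methyl prenyl carbonate with bis(pinacolato)diboron. Heated gently with 13 in toluene, it should transfer the prenyl group through its unsubstituted terminus and, after aqueous work-up, give the linear carbinol, rejoining the route at 16.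

Step 3, the cycloaddition. Facial selectivity with so small a dienophile may be poor, ene reactions at the ring may compete, and the triene may aromatise before it reacts. The fallback sets out from 1 and reaches the protected cis-enediol without a cycloaddition.
- Hydroxylation of the kinetic C6 enolate (LDA, −78 °C, then 2-(phenylsulfonyl)-3-phenyloxaziridine) should occur trans to the isopropenyl group and give (5S,6S)-6-hydroxy-2-methyl-5-(prop-1-en-2-yl)cyclohex-2-en-1-one F1.
- Silylation gives (5S,6S)-6-(tert-butyldimethylsilyloxy)-2-methyl-5-(prop-1-en-2-yl)cyclohex-2-en-1-one F2.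
- Alkaline hydrogen peroxide should epoxidise the enone trans to the isopropenyl group, giving (1R,3S,4S,6R)-3-(tert-butyldimethylsilyloxy)-1-methyl-4-(prop-1-en-2-yl)-7-oxabicyclo[4.1.0]heptan-2-one F3.
- Wharton transposition (hydrazine hydrate, catalytic acetic acid, methanol) turns the epoxy ketone into the transposed allylic alcohol with the C3–O bond retained: (1R,4R,5S)-4-(tert-butyldimethylsilyloxy)-2-methyl-5-(prop-1-en-2-yl)cyclohex-2-en-1-ol F4.
- A second silylation rejoins the route at 10.

Step 12, the ene reaction. Hydrogen abstraction from the methyl groups would give the secondary hydroperoxide with an isopropenyl terminus, and the polyfunctional product may degrade under irradiation. The fallback sets out from 20 and fixes the regiochemistry by ionic steps. Bromohydroperoxidation of the prenyl alkene (1,3-dibromo-5,5-dimethylhydantoin, anhydrous ethereal hydrogen peroxide, −40 °C) should open the bromonium ion at the tertiary carbon and give (1S,3S,4R,6S)-6-(5-bromo-6-hydroperoxy-6-methyl-3-oxohept-1-en-2-yl)-3,4-dihydroxy-3-methyl-2-oxocyclohexyl 3-methylbutanoate F6. Brief treatment with triethylamine in dichloromethane at 0 °C should then remove hydrogen bromide from this β-bromo ketone by an E1cB pathway and give the E-enone, arriving at 21.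

**Further compounds**

F1 | step 3 | (5S,6S)-6-hydroxy-2-methyl-5-(prop-1-en-2-yl)cyclohex-2-en-1-one | C=C(C)[C@@H]1CC=C(C)C(=O)[C@H]1O
F2 | step 3 | (5S,6S)-6-(tert-butyldimethylsilyloxy)-2-methyl-5-(prop-1-en-2-yl)cyclohex-2-en-1-one | C=C(C)[C@@H]1CC=C(C)C(=O)[C@H]1O[Si](C)(C)C(C)(C)C
F3 | step 3 | (1R,3S,4S,6R)-3-(tert-butyldimethylsilyloxy)-1-methyl-4-(prop-1-en-2-yl)-7-oxabicyclo[4.1.0]heptan-2-one | C=C(C)[C@@H]1C[C@H]2O[C@@]2(C)C(=O)[C@H]1O[Si](C)(C)C(C)(C)C
F4 | step 3 | (1R,4R,5S)-4-(tert-butyldimethylsilyloxy)-2-methyl-5-(prop-1-en-2-yl)cyclohex-2-en-1-ol | C=C(C)[C@@H]1C[C@@H](O)C(C)=C[C@H]1O[Si](C)(C)C(C)(C)C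
F5 | step 8 | 4,4,5,5-tetramethyl-2-(2-methylbut-3-en-2-yl)-1,3,2-dioxaborolane | C=CC(C)(C)B1OC(C)(C)C(C)(C)O1
F6 | step 12 | (1S,3S,4R,6S)-6-(5-bromo-6-hydroperoxy-6-methyl-3-oxohept-1-en-2-yl)-3,4-dihydroxy-3-methyl-2-oxocyclohexyl 3-methylbutanoate (both epimers at C–Br) | C=C(C(=O)CC(Br)C(C)(C)OO)[C@@H]1C[C@@H](O)[C@](C)(O)C(=O)[C@H]1OC(=O)CC(C)C
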